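**Retrosynthetic overview**
1. Feature: the heptane chain C1–C7 of 17 carries the same 4-hydroxy-3-methoxyphenyl ring at C1 and at C7, and C3 (C=O) and C5 (CHOH) differ only in oxidation level. 17 is therefore the mono-ketone of a C2-symmetric (3S,5S)-heptane-3,5-diol whose two carbinols are homotopic.
2. The C3 ketone goes back to that diol (13). One hydroxyl is singled out, without statistical loss, through a 2-phenyl-1,3-dioxane (14) and its reductive opening to the mono-benzyl ether (15).
3. C1–C2 and C6–C7 are cut together. This gives (2R,4R)-1,2:4,5-diepoxypentane 6 (C2–C6) and two equivalents of the vanillin-derived benzyl Grignard 11 (C1 and C7 with their arenes).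
4. 6 goes back through the (2R,4R)-dichlorodiol 5 to 1,5-dichloropentane-2,4-dione 4, made from acetylacetone and chloroacetyl chloride. A Ru-BINAP hydrogenation of 4 sets both centres.
5. Ring order: both arenes are bought with vanillin. The two oxiranes close in step 3 and open in step 8, and the dioxane closes in step 9 and opens in step 10, so no ring made on the way remains.

Key step: step 8

Remark: chain locants C1–C7 are those of the target heptan-3-one. The (S)-BINAP antipode is assigned by analogy with the known sense of 4-chloroacetoacetate reduction, which gives the (R)-chlorohydrin with this ligand.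

Step 1
Reactants: 1 acetylacetone (pentane-2,4-dione); 2 chloroacetyl chloride (excess)
Product: 4 1,5-dichloropentane-2,4-dione, via copper(II) chelate 3 (not isolated)
Conditions: AlCl3 (3 equiv), PhNO2, 60 °C; ice/aq HCl, Et2O; aq Cu(OAc)2, solid filtered, washed and carried on moist; 10% aq H2SO4/Et2O; distil
Reagents that add atoms: copper(II) acetate, CC(=O)[O-].CC(=O)[O-].[Cu+2] (supplies the copper of 3 only; nothing from it remains in 4)
Why: Lewis acid acyl exchange (C-acylation of the aluminium-bound acetylacetonate by 2, then loss of acetyl chloride, twice over) keeps the central CH2 of 1 and replaces both acetyl groups by chloroacetyl groups, and catch-and-release through the sparingly soluble copper(II) bis-chelate 3 should free the dione from nitrobenzene and from half-exchanged material.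

Step 2
Reactants: 4 1,5-dichloropentane-2,4-dione
Product: 5 (2R,4R)-1,5-dichloropentane-2,4-diol
Conditions: [RuCl2((S)-BINAP)]2·NEt3 (0.2 mol%), H2 (85 atm), MeOH, 75 °C; recrystallise
Reagents that add atoms: none
Why: Noyori asymmetric hydrogenation of a 1,3-diketone, in which each ketone is reduced under catalyst control while chelated to ruthenium through the neighbouring oxygen, the (S)-ligand gives R at a carbinol flanked by CH2Cl, and two successive selective events divert the minor sense into the meso diol, which recrystallisation should remove.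

Step 3
Reactants: 5 (2R,4R)-1,5-dichloropentane-2,4-diol
Product: 6 (2R,4R)-1,2:4,5-diepoxypentane
Conditions: powdered KOH (4 equiv), Et2O, 0 °C → rt; filter, careful distillation
Reagents that add atoms: none
Why: Twofold intramolecular Williamson reaction (3-exo-tet SN2 of each alkoxide on its own CH2Cl carbon), in which the C–O bonds at C2 and C4 take no part, so both centres stay R.

Step 4
Reactants: 7 vanillin
Product: 8 4-benzyloxy-3-methoxybenzaldehyde
Conditions: BnBr, K2CO3, DMF, rt
Reagents that add atoms: benzyl bromide, BrCc1ccccc1
Why: Williamson etherification of the acidic para-formyl phenol masks the one proton a Grignard reagent could not tolerate with a group that leaves by hydrogenolysis at the end.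

Step 5
Reactants: 8 4-benzyloxy-3-methoxybenzaldehyde
Product: 9 (4-benzyloxy-3-methoxyphenyl)methanol
Conditions: NaBH4, MeOH/THF, 0 °C
Reagents that add atoms: none
Why: Borohydride reduction of an aromatic aldehyde, to which the two aryl ethers are inert.

Step 6
Reactants: 9 (4-benzyloxy-3-methoxyphenyl)methanol
Product: 10 4-benzyloxy-3-methoxybenzyl chloride
Conditions: SOCl2 (1.2 equiv), CH2Cl2, 0 °C
Reagents that add atoms: thionyl chloride, O=S(Cl)Cl
Why: Chlorodehydroxylation through the chlorosulfite ester is fast at 0 °C because the para-alkoxy group stabilises the benzylic cation, and the chloride is used promptly since the same activation makes it labile.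

Step 7
Reactants: 10 4-benzyloxy-3-methoxybenzyl chloride
Product: 11 4-benzyloxy-3-methoxybenzylmagnesium chloride (THF solution, titrated and used at once)
Conditions: Mg turnings (5 equiv, I2-activated), THF, 0 °C, slow addition of 10 to a final ca. 0.2 M
Reagents that add atoms: magnesium, [Mg]
Why: Grignard formation by oxidative insertion of magnesium into the benzylic C–Cl bond, where excess activated metal, low temperature and slow addition keep the standing concentration of 10 low so that insertion outruns Wurtz coupling, and the aryl ethers are inert.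

Step 8
Reactants: 6 (2R,4R)-1,2:4,5-diepoxypentane; 11 4-benzyloxy-3-methoxybenzylmagnesium chloride (4 equiv, two incorporated)
Product: 13 (3S,5S)-1,7-bis(4-benzyloxy-3-methoxyphenyl)heptane-3,5-diol, via mono-opened epoxy alkoxide 12 (not isolated)
Conditions: CuI (20 mol% on 6), THF, −40 °C; add 6, → 0 °C; sat. aq NH4Cl
Reagents that add atoms: none
Why: Excess 11 transmetallates CuI to a magnesium benzylcuprate, which attacks the CH2 terminus of one oxirane by SN2 (oxidative addition to copper, then reductive elimination) and forms C1–C2 to give 12, and the same event on the C2-related oxirane forms C6–C7. The closest known reaction type is the copper-catalysed Grignard opening of monosubstituted epoxides, run here in both directions on a C2-symmetric bis-epoxide. No ring is closed and both oxirane rings are opened. No stereocentre is created, because the C–O bonds at the two stereogenic carbons are untouched and the configuration set in step 2 is carried over, the descriptor changing from R to S only because the new CH2CH2Ar arm ranks below the central CH2 whereas the oxirane CH2 ranked above it. The only selectivity needed is regioselectivity (terminal CH2 against internal CH), which the steric bias of a monosubstituted oxirane towards a soft cuprate provides. Low temperature, copper catalysis and the excess of 11 should keep chloride opening and attack of the first alkoxide on the second oxirane slower than C–C bond formation.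

Step 9
Reactants: 13 (3S,5S)-1,7-bis(4-benzyloxy-3-methoxyphenyl)heptane-3,5-diol
Product: 14 (4S,6S)-4,6-bis[2-(4-benzyloxy-3-methoxyphenyl)ethyl]-2-phenyl-1,3-dioxane
Conditions: PhCH(OMe)2 (1.5 equiv), CSA (5 mol%), 4 Å MS, CH2Cl2, rt
Reagents that add atoms: benzaldehyde dimethyl acetal, COC(OC)c1ccccc1
Why: Acid-catalysed transacetalisation to the six-membered 2-phenyl-1,3-dioxane is familiar from anti-pentane-2,4-diol acetals (phenyl equatorial, one arm axial), and because O3 and O5 are related by the C2 axis of 13 the acetal carbon is not stereogenic and a single acetal should form.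

Step 10
Reactants: 14 (4S,6S)-4,6-bis[2-(4-benzyloxy-3-methoxyphenyl)ethyl]-2-phenyl-1,3-dioxane
Product: 15 (3S,5S)-5-benzyloxy-1,7-bis(4-benzyloxy-3-methoxyphenyl)heptan-3-ol
Conditions: DIBAL-H (4 equiv), CH2Cl2, −78 → 0 °C; aq Rochelle salt
Reagents that add atoms: none
Why: Reductive cleavage of a benzylidene acetal with DIBAL-H (aluminium coordination to one ring oxygen, C–O ionisation, hydride delivery to the oxocarbenium ion) leaves a benzyl ether on one oxygen and a free hydroxyl on the other, and since breaking either C–O bond gives the same compound, exactly one of the homotopic carbinols is protected.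

Step 11
Reactants: 15 (3S,5S)-5-benzyloxy-1,7-bis(4-benzyloxy-3-methoxyphenyl)heptan-3-ol
Product: 16 (5S)-5-benzyloxy-1,7-bis(4-benzyloxy-3-methoxyphenyl)heptan-3-one
Conditions: Dess–Martin periodinane (1.3 equiv), CH2Cl2, 0 °C → rt
Reagents that add atoms: none
Why: Dess–Martin oxidation is chosen because it needs no amine base that could trigger E1cB loss of the β-benzyloxy group, and C5 is untouched and stays S.

Step 12
Reactants: 16 (5S)-5-benzyloxy-1,7-bis(4-benzyloxy-3-methoxyphenyl)heptan-3-one
Product: 17 (5S)-5-hydroxy-1,7-bis(4-hydroxy-3-methoxyphenyl)heptan-3-one (target)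
Conditions: H2 (1 atm), 20% Pd(OH)2/C, EtOAc–EtOH, rt
Reagents that add atoms: none
Why: Catalytic hydrogenolysis over Pearlman's catalyst in a neutral solvent removes the two aryl benzyl ethers and the secondary alkyl benzyl ether, under conditions where the dialkyl ketone, the arenes and the acid- and base-sensitive β-hydroxy ketone should persist and no bond at C5 is exchanged.

**Compound list**
1 | acetylacetone (pentane-2,4-dione) | CC(=O)CC(C)=O | starting material
2 | chloroacetyl chloride | ClCC(Cl)=O | starting material
3 | copper(II) bis[(Z)-1,5-dichloro-4-oxopent-2-en-2-olate] (chelate of 4) | ClCC(=O)/C=C(/CCl)[O-].ClCC(=O)/C=C(/CCl)[O-].[Cu+2] | intermediate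
4 | 1,5-dichloropentane-2,4-dione | ClCC(=O)CC(=O)CCl | intermediate
5 | (2R,4R)-1,5-dichloropentane-2,4-diol | ClC[C@H](O)C[C@@H](O)CCl | intermediate
6 | (2R,4R)-1,2:4,5-diepoxypentane | C1O[C@@H]1C[C@@H]1CO1 | intermediate
7 | vanillin | COc1cc(C=O)ccc1O | starting material
8 | 4-benzyloxy-3-methoxybenzaldehyde | COc1cc(C=O)ccc1OCc1ccccc1 | intermediate
9 | (4-benzyloxy-3-methoxyphenyl)methanol | COc1cc(CO)ccc1OCc1ccccc1 | intermediate
10 | 4-benzyloxy-3-methoxybenzyl chloride | COc1cc(CCl)ccc1OCc1ccccc1 | intermediate
11 | 4-benzyloxy-3-methoxybenzylmagnesium chloride | COc1cc(C[Mg]Cl)ccc1OCc1ccccc1 | intermediate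
12 | chloromagnesium alkoxide of (2S)-4-(4-benzyloxy-3-methoxyphenyl)-1-[(2R)-oxiran-2-yl]butan-2-ol | COc1cc(CC[C@H](O[Mg]Cl)C[C@@H]2CO2)ccc1OCc1ccccc1 | intermediate
13 | (3S,5S)-1,7-bis(4-benzyloxy-3-methoxyphenyl)heptane-3,5-diol | COc1cc(CC[C@H](O)C[C@@H](O)CCc2ccc(OCc3ccccc3)c(OC)c2)ccc1OCc1ccccc1 | intermediate
14 | (4S,6S)-4,6-bis[2-(4-benzyloxy-3-methoxyphenyl)ethyl]-2-phenyl-1,3-dioxane | COc1cc(CC[C@H]2C[C@H](CCc3ccc(OCc4ccccc4)c(OC)c3)OC(c3ccccc3)O2)ccc1OCc1ccccc1 | intermediate
15 | (3S,5S)-5-benzyloxy-1,7-bis(4-benzyloxy-3-methoxyphenyl)heptan-3-ol | COc1cc(CC[C@H](O)C[C@@H](OCc2ccccc2)CCc2ccc(OCc3ccccc3)c(OC)c2)ccc1OCc1ccccc1 | intermediate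
16 | (5S)-5-benzyloxy-1,7-bis(4-benzyloxy-3-methoxyphenyl)heptan-3-one | COc1cc(CCC(=O)C[C@@H](OCc2ccccc2)CCc2ccc(OCc3ccccc3)c(OC)c2)ccc1OCc1ccccc1 | intermediate
17 | (5S)-5-hydroxy-1,7-bis(4-hydroxy-3-methoxyphenyl)heptan-3-one | COc1cc(CCC(=O)C[C@@H](O)CCc2ccc(O)c(OC)c2)ccc1O | target

Total step count: 12.
Longest linear sequence: 9 (steps 4–12, from vanillin). The diepoxide branch (steps 1–3) joins at step 8.

**Steps most likely to fail**

Step 7. Wurtz-type homocoupling of the electron-rich benzylic chloride with freshly formed organomagnesium may compete with insertion and leave a solution of low titre.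
- The fallback sets out from 10 (with 6) and returns at 13. It replaces the organomagnesium with a sulfone-stabilised benzylic carbanion.
- Chloride 10 is displaced with PhSO2Na in DMF to give 4-benzyloxy-3-methoxybenzyl phenyl sulfone F1.
- n-BuLi in THF at −78 °C gives the α-lithio sulfone F2. An excess of it opens both oxiranes of 6 at their CH2 termini (THF/DMPU, −78 °C → rt).
- The product is 1,7-bis(4-benzyloxy-3-methoxyphenyl)-1,7-bis(phenylsulfonyl)heptane-3,5-diol F3. Its carbinol centres are spatially as in 13 but formally 3R,5R, because the sulfonyl-bearing arm now outranks C4. The epimers at C1 and C7 are of no consequence.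
- Reductive desulfonylation with Na(Hg), Na2HPO4 in MeOH/THF should spare the benzyl ethers. It cannot eliminate, since the hydroxyls are γ to sulfur, and it gives 13.

Step 8. The second opening may lag behind the first, so that the magnesium alkoxide from the first opening closes onto the remaining oxirane, or chloride opens it in competition with carbon.
- The fallback sets out from 6 (with 11) and returns at 15. It opens one oxirane at a time and breaks the symmetry at that stage.
- An excess of 6 (surplus recovered by distillation) is treated with one equivalent of 11 under CuI catalysis and worked up to give (2S)-4-(4-benzyloxy-3-methoxyphenyl)-1-[(2R)-oxiran-2-yl]butan-2-ol F4.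
- The carbinol is capped under neutral conditions with 2-benzyloxy-1-methylpyridinium triflate and MgO in PhCF3. This gives (2R)-2-[(2S)-2-benzyloxy-4-(4-benzyloxy-3-methoxyphenyl)butyl]oxirane F5, which has no free alkoxide.
- A second copper-catalysed opening with 11 gives 15 directly, so steps 9 and 10 are no longer needed.

Step 12. The secondary alkyl benzyl ether may cleave much more slowly than the two aryl benzyl ethers. On prolonged exposure, acidic catalyst sites may cause β-elimination followed by saturation, which would erase the C5 stereocentre.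
- The fallback sets out from 13 and returns at 17. It replaces the acetal/benzyl desymmetrisation with a silyl group that is removed without hydrogen.
- Diol 13 is monosilylated (NaH, 1 equiv, then TBSCl, THF). The hydroxyls are homotopic, so only one mono-ether is possible, and unreacted diol is recycled. The product is (3S,5S)-1,7-bis(4-benzyloxy-3-methoxyphenyl)-5-(tert-butyldimethylsilyloxy)heptan-3-ol F6.
- Dess–Martin oxidation gives (5S)-1,7-bis(4-benzyloxy-3-methoxyphenyl)-5-(tert-butyldimethylsilyloxy)heptan-3-one F7.
- HF·pyridine in THF at 0 °C gives (5S)-1,7-bis(4-benzyloxy-3-methoxyphenyl)-5-hydroxyheptan-3-one F8.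
- A brief hydrogenolysis (H2, Pd/C, EtOAc) then has to remove only the two fast-cleaving aryl benzyl ethers to reach 17.

**Further compounds**
F1 | step 7 | 4-benzyloxy-3-methoxybenzyl phenyl sulfone | COc1cc(CS(=O)(=O)c2ccccc2)ccc1OCc1ccccc1
F2 | step 7 | α-lithio-4-benzyloxy-3-methoxybenzyl phenyl sulfone | COc1cc(C([Li])S(=O)(=O)c2ccccc2)ccc1OCc1ccccc1
F3 | step 7 | (3R,5R)-1,7-bis(4-benzyloxy-3-methoxyphenyl)-1,7-bis(phenylsulfonyl)heptane-3,5-diol, epimers at C1/C7 | COc1cc(C(C[C@H](O)C[C@@H](O)CC(c2ccc(OCc3ccccc3)c(OC)c2)S(=O)(=O)c2ccccc2)S(=O)(=O)c2ccccc2)ccc1OCc1ccccc1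
F4 | step 8 | (2S)-4-(4-benzyloxy-3-methoxyphenyl)-1-[(2R)-oxiran-2-yl]butan-2-ol | COc1cc(CC[C@H](O)C[C@@H]2CO2)ccc1OCc1ccccc1
F5 | step 8 | (2R)-2-[(2S)-2-benzyloxy-4-(4-benzyloxy-3-methoxyphenyl)butyl]oxirane | COc1cc(CC[C@H](OCc2ccccc2)C[C@@H]2CO2)ccc1OCc1ccccc1
F6 | step 12 | (3S,5S)-1,7-bis(4-benzyloxy-3-methoxyphenyl)-5-(tert-butyldimethylsilyloxy)heptan-3-ol | COc1cc(CC[C@H](O)C[C@@H](O[Si](C)(C)C(C)(C)C)CCc2ccc(OCc3ccccc3)c(OC)c2)ccc1OCc1ccccc1
F7 | step 12 | (5S)-1,7-bis(4-benzyloxy-3-methoxyphenyl)-5-(tert-butyldimethylsilyloxy)heptan-3-one | COc1cc(CCC(=O)C[C@@H](O[Si](C)(C)C(C)(C)C)CCc2ccc(OCc3ccccc3)c(OC)c2)ccc1OCc1ccccc1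
F8 | step 12 | (5S)-1,7-bis(4-benzyloxy-3-methoxyphenyl)-5-hydroxyheptan-3-one | COc1cc(CCC(=O)C[C@@H](O)CCc2ccc(OCc3ccccc3)c(OC)c2)ccc1OCc1ccccc1
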